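**Retrosynthetic overview**

1. Numbering: caryophyllane half C1–C15 (cyclobutane C1, C9, C10, C11; nine-membered ring C1–C9; C14 = CO2H carbon on C4; C15 = CH2 on C8); labdane half C1′–C20′; the cyclohexene is C4–C5–C15′–C14′=C13′–C12′. Enabling feature: the exocyclic C8=C15 methylene of the nine-membered ring, i.e. the C7(sp3)–C8(sp2) bond between a ring CH2 and a 1,1-disubstituted alkene carbon next to cyclobutane C9, so that the ring closure itself can deliver the methylene.
2. Disconnections: C7–C8 by intramolecular Suzuki–Miyaura coupling (alkenyl triflate + primary alkylboronate); C3–C4 by alkylation of a cis-fused γ-lactone enolate (quaternary C4, union of the cyclobutane block with the core).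
3. The cyclohexene comes from a Diels–Alder reaction of trans-communic ester with a chiral 5-alkoxybutenolide. This ring-locked (Z)-enoate gives a temporary lactone C14(=O)–O–C6 that places the carboxyl cis to C6 and is later opened by hydrolysis and Wittig reaction. The cyclobutane comes from [2+2] photocycloaddition of the same butenolide with 2-methylpropene.
4. Ring order: decalin (purchased) → cyclobutane (step 1) → cyclohexene (step 8) → nine-membered ring last (step 16).

Key step: step 16

Remark: trans-communic acid and (5S)-5-[(1S,2R,5S)-menthyloxy]furan-2(5H)-one (the butenolide made from (+)-menthol) are taken as purchasable; atom numbers below are those of overview line 1.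

Step 1
Reactants: 1 (5S)-5-[(1S,2R,5S)-menthyloxy]furan-2(5H)-one; 2 2-methylpropene
Product: 3 (1R,4S,5R)-4-[(1S,2R,5S)-menthyloxy]-6,6-dimethyl-3-oxabicyclo[3.2.0]heptan-2-one
Conditions: hν (medium-pressure Hg lamp, quartz), acetone/MeCN, excess 2-methylpropene, −30 °C
Reagents that add atoms: none
Why: Sensitized enone–alkene [2+2] photocycloaddition should give the cis-fused cyclobutane head-to-tail (CMe2 on the β-carbon, the usual outcome for cyclic enones and 1,1-dialkylethenes) on the face anti to the menthyloxy group, which fixes C1 as R, while the minor facial and head-to-head adducts are diastereomers of 3 and are removed by chromatography.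

Step 2
Reactants: 3 (1R,4S,5R)-4-[(1S,2R,5S)-menthyloxy]-6,6-dimethyl-3-oxabicyclo[3.2.0]heptan-2-one
Product: 4 (1R,5R)-4-hydroxy-6,6-dimethyl-3-oxabicyclo[3.2.0]heptan-2-one (lactol, both C4 epimers)
Conditions: 2 M HCl, 1,4-dioxane, 60 °C
Reagents that add atoms: water, O
Why: Aqueous acid hydrolysis of the lactone acetal (a pseudo-ester) releases the auxiliary and should give the pseudo-acid lactol with both ring stereocenters untouched.

Step 3
Reactants: 4 (1R,5R)-4-hydroxy-6,6-dimethyl-3-oxabicyclo[3.2.0]heptan-2-one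
Product: 5 (1R,2R)-2-ethenyl-3,3-dimethylcyclobutane-1-carboxylic acid (cis)
Conditions: Ph3PCH3Br, KN(SiMe3)2 (3 equiv), THF, −78 → 0 °C; then 1 M HCl
Reagents that add atoms: methyltriphenylphosphonium bromide, C[P+](c1ccccc1)(c1ccccc1)c1ccccc1.[Br-]
Why: Wittig methylenation of the lactol, which opens under base to the aldehyde carboxylate, should install C3 as the vinyl CH2, the low temperature keeping enolization at C1 slow, and any trans acid formed is purged in step 4 because only the cis acid can lactonize.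

Step 4
Reactants: 5 (1R,2R)-2-ethenyl-3,3-dimethylcyclobutane-1-carboxylic acid
Product: 8 (1R,6R)-7,7-dimethyl-3-oxabicyclo[4.2.0]octan-2-one, via bis(9-BBN) adduct 6 (not isolated), via hydroxy acid 7 (not isolated)
Conditions: 9-BBN (2.2 equiv), THF, 0 °C → rt; NaOH, H2O2, 0 °C; then HCl to pH 2, TsOH (catalytic), toluene, 40 °C
Reagents that add atoms: hydrogen peroxide, OO
Why: Anti-Markovnikov hydroboration–oxidation of the vinyl group gives the primary alcohol at C3, which closes with the cis carboxylic acid to the δ-lactone, so that lactonization doubles as a stereochemical filter for the cis (1R,6R) series.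

Step 5
Reactants: 8 (1R,6R)-7,7-dimethyl-3-oxabicyclo[4.2.0]octan-2-one
Product: 10 (1R,2R)-2-(2-iodoethyl)-3,3-dimethylcyclobutane-1-carboxylic acid, via iodo silyl ester 9 (not isolated)
Conditions: Me3SiI (1.5 equiv), CH2Cl2, rt; then H2O
Reagents that add atoms: iodotrimethylsilane, C[Si](C)(C)I
Why: Iodotrimethylsilane cleaves the lactone by silylation of the carbonyl oxygen and SN2 attack of iodide on the primary O–CH2 carbon (alkyl–oxygen fission), and hydrolysis of the silyl ester on work-up gives the ω-iodo acid.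

Step 6
Reactants: 10 (1R,2R)-2-(2-iodoethyl)-3,3-dimethylcyclobutane-1-carboxylic acid
Product: 12 (1R,2R)-2-(2-iodoethyl)-N-methoxy-N,3,3-trimethylcyclobutane-1-carboxamide, via acid chloride 11 (not isolated)
Conditions: (COCl)2, DMF (catalytic), CH2Cl2, 0 °C → rt; then MeNH(OMe)·HCl, pyridine, 0 °C
Reagents that add atoms: N,O-dimethylhydroxylamine hydrochloride, CNOC.Cl
Why: Acid chloride formation under non-basic conditions (so that no carboxylate can displace the iodide and re-form the lactone) followed by N-acylation gives the N-methoxy-N-methyl amide, a latent methyl ketone that tolerates ester enolates and ylides.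

Step 7
Reactants: 13 trans-communic acid
Product: 14 2-(trimethylsilyl)ethyl trans-communate
Conditions: Me3SiCH2CH2OH, PPh3, DIAD, THF, 0 °C → rt
Reagents that add atoms: 2-(trimethylsilyl)ethanol, C[Si](C)(C)CCO
Why: In the Mitsunobu esterification the unhindered primary alcohol is activated and the hindered axial C19′ carboxylate only acts as nucleophile, which gives an ester that fluoride can later cleave without attack at the neopentyl-type carbonyl.

Step 8
Reactants: 14 2-(trimethylsilyl)ethyl trans-communate; 1 (5S)-5-[(1S,2R,5S)-menthyloxy]furan-2(5H)-one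
Product: 15 Diels–Alder lactone acetal (cyclohexene C4–C5–C15′–C14′=C13′–C12′ cis-fused at C4/C5 to the γ-lactone C14(=O)–O–C6H(O-menthyl); 6S; H-4 cis to H-5 and H-12′)
Conditions: toluene, 115 °C (sealed tube), BHT (catalytic), 72 h
Reagents that add atoms: none
Why: In this thermal Diels–Alder reaction the butenolide acts as a ring-locked (Z)-enoate, so that the C14 carbonyl and C6 become cis on the new cyclohexene, the diene adds to the face anti to the menthyloxy group (absolute configuration at C4 and C5), the endo transition state places the C12′ substituent cis to the lactone carbonyl, and the "ortho" orientation of the 1-alkyl diene joins C12′ to the α-carbon and keeps this terminus away from the acetal.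

Step 9
Reactants: 15 Diels–Alder lactone acetal; 12 (1R,2R)-2-(2-iodoethyl)-N-methoxy-N,3,3-trimethylcyclobutane-1-carboxamide
Product: 17 C4-alkylated lactone acetal (C4 quaternary; C3 on the face formerly held by H-4), via lithium enolate 16 (not isolated)
Conditions: LiN(iPr)2 (1.05 equiv), THF, −78 °C; DMPU; then 12, −78 → −40 °C
Reagents that add atoms: none
Why: The lithium enolate of the cis-fused γ-lactone is alkylated by the primary iodide on its convex face, anti to the ring bond C5–C15′ and to the C12′ substituent, so that the cis ring fusion is retained and the quaternary C4 is set with C3 trans to C6 (enolate alkylation forming a fully substituted carbon).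

Step 10
Reactants: 17 C4-alkylated lactone acetal
Product: 18 lactol (pseudo-acid; C6–OH in place of O-menthyl, both C6 epimers)
Conditions: 2 M HCl, THF, 45 °C
Reagents that add atoms: water, O
Why: Dilute aqueous acid hydrolyses the lactone acetal to the pseudo-acid and frees the auxiliary, while the exocyclic alkene, the silylethyl ester and the amide should survive these mild conditions.

Step 11
Reactants: 18 lactol
Product: 19 vinyl acid (C5–CH=CH2 = C6=C7; C4–CO2H = C14)
Conditions: Ph3PCH3Br, KN(SiMe3)2 (2.5 equiv), THF, −78 → 0 °C; then aq. NH4Cl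
Reagents that add atoms: methyltriphenylphosphonium bromide, C[P+](c1ccccc1)(c1ccccc1)c1ccccc1.[Br-]
Why: Wittig methylenation of the aldehyde carboxylate formed from the lactol under base converts the temporary lactone into the C5 vinyl group and the free C14 acid, the aldehyde reacting far faster with the ylide than the amide or the hindered ester.

Step 12
Reactants: 19 vinyl acid
Product: 20 bis[2-(trimethylsilyl)ethyl] ester (C14 and C19′)
Conditions: Me3SiCH2CH2OH, PPh3, DIAD, THF, 0 °C → rt
Reagents that add atoms: 2-(trimethylsilyl)ethanol, C[Si](C)(C)CCO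
Why: Mitsunobu esterification again lets the hindered tertiary C14 carboxylate act only as the nucleophile toward the activated primary alcohol.

Step 13
Reactants: 20 bis[2-(trimethylsilyl)ethyl] ester
Product: 22 trans methyl ketone (C9–C(=O)CH3; cyclobutane 1R,9S), via cis methyl ketone 21 (not isolated)
Conditions: MeMgBr (3 equiv), THF, −20 → 0 °C; aq. NH4Cl; then K2CO3, MeOH, 40 °C
Reagents that add atoms: methylmagnesium bromide, C[Mg]Br
Why: Addition of MeMgBr to the N-methoxy-N-methyl amide stops at the ketone because of the stable magnesium chelate, and base equilibration through the enolate then should convert the cis ketone into the more stable trans-1,2-disubstituted cyclobutane, which sets C9 as in the target (C15 enters as the methyl group).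

Step 14
Reactants: 22 trans methyl ketone
Product: 24 alkenyl triflate (C9–C(OTf)=CH2), via potassium enolate 23 (not isolated)
Conditions: KN(SiMe3)2, THF, −78 °C; PhNTf2, −78 → −20 °C; aq. NH4Cl
Reagents that add atoms: N-phenylbis(trifluoromethanesulfonimide), O=S(=O)(N(c1ccccc1)S(=O)(=O)C(F)(F)F)C(F)(F)F
Why: Kinetic deprotonation at the methyl group (enolization toward the cyclobutane methine would give a strained exocyclic double bond) and O-sulfonylation of the enolate give the 1,1-disubstituted alkenyl triflate in which C15 is already the future methylene.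

Step 15
Reactants: 24 alkenyl triflate
Product: 25 pinacol boronate (C5–CH2CH2–B, boron on C7)
Conditions: [Ir(cod)Cl]2 (2.5 mol %), dppm (5 mol %), pinacolborane (1.5 equiv), CH2Cl2, rt
Reagents that add atoms: pinacolborane, [H]B1OC(C)(C)C(C)(C)O1
Why: Iridium-catalysed hydroboration with pinacolborane is selective for monosubstituted terminal alkenes and should give the linear primary boronate at C7, leaving the 1,1-disubstituted C8′=C17′ alkene, the trisubstituted ring alkene and the electron-poor alkenyl triflate untouched.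

Step 16
Reactants: 25 pinacol boronate
Product: 26 bis[2-(trimethylsilyl)ethyl] ester of the target
Conditions: Pd(OAc)2 (10 mol %), RuPhos (20 mol %), K3PO4, toluene/H2O, 80 °C, syringe-pump addition of 25 (final 1 mM)
Reagents that add atoms: none
Why: Zerovalent palladium (formed in situ from Pd(OAc)2 and the phosphine) adds oxidatively to the alkenyl C8–OTf bond, the phosphate-activated primary C7 boronate transmetalates, and reductive elimination forms the C7–C8 bond. The closest known reaction type is the intramolecular sp3–sp2 Suzuki–Miyaura coupling (B-alkyl macrocyclization), which has been used to close nine-membered carbocycles of terpenoids. The nine-membered ring is closed end to end by this single C(sp3)–C(sp2) bond, and because the electrophile is a 1,1-disubstituted alkenyl triflate the C8=C15 methylene ends exocyclic with no alkene geometry or position to control. No new stereocenter is formed, and the ring stereocenters C1, C4, C5 and C9 set earlier cannot epimerize under the mildly basic conditions. The step needs cyclization to outrun oligomerization, protodeboronation and β-hydride elimination: the trans arrangement of the two arms on the cyclohexene (C4/C5) and on the cyclobutane (C1/C9) points the termini toward each other, slow addition keeps the substrate at millimolar concentration, and the bulky electron-rich biarylphosphine speeds reductive elimination. Chemoselectivity follows from the single C–B and single C–OTf bond in 25, the hindered esters and the other alkenes being inert.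

Step 17
Reactants: 26 bis[2-(trimethylsilyl)ethyl] ester of the target
Product: 27 CNP0330729.1 (target diacid)
Conditions: Bu4NF (6 equiv), THF, rt → 40 °C; then aq. HCl to pH 3
Reagents that add atoms: none
Why: Fluoride attacks silicon in both 2-(trimethylsilyl)ethyl groups and β-elimination releases ethene and the two carboxylates, so that the hindered esters are cleaved without nucleophilic attack at carbonyl and without isomerization of the alkenes (fluoride-induced fragmentation).

**Compound list**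

1 | (5S)-5-[(1S,2R,5S)-menthyloxy]furan-2(5H)-one | O=C1C=C[C@@H](O[C@H]2C[C@@H](C)CC[C@@H]2C(C)C)O1 | starting material
2 | 2-methylpropene | C=C(C)C | starting material
3 | (1R,4S,5R)-4-[(1S,2R,5S)-menthyloxy]-6,6-dimethyl-3-oxabicyclo[3.2.0]heptan-2-one | O=C1O[C@H](O[C@H]3C[C@@H](C)CC[C@@H]3C(C)C)[C@@H]2[C@H]1CC2(C)C | intermediate
4 | (1R,5R)-4-hydroxy-6,6-dimethyl-3-oxabicyclo[3.2.0]heptan-2-one (lactol, C4 epimers) | O=C1OC(O)[C@@H]2[C@H]1CC2(C)C | intermediate
5 | (1R,2R)-2-ethenyl-3,3-dimethylcyclobutane-1-carboxylic acid | C=C[C@@H]1[C@H](C(=O)O)CC1(C)C | intermediate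
6 | bis(9-BBN) adduct of 5 (B-alkyl at C3, acyloxyborane at C8) | C(CB1C2CCCC1CCC2)[C@@H]1[C@H](C(=O)OB2C3CCCC2CCC3)CC1(C)C | intermediate
7 | (1R,2R)-2-(2-hydroxyethyl)-3,3-dimethylcyclobutane-1-carboxylic acid | OCC[C@@H]1[C@H](C(=O)O)CC1(C)C | intermediate
8 | (1R,6R)-7,7-dimethyl-3-oxabicyclo[4.2.0]octan-2-one | O=C1OCC[C@@H]2[C@H]1CC2(C)C | intermediate
9 | trimethylsilyl (1R,2R)-2-(2-iodoethyl)-3,3-dimethylcyclobutane-1-carboxylate | ICC[C@@H]1[C@H](C(=O)O[Si](C)(C)C)CC1(C)C | intermediate
10 | (1R,2R)-2-(2-iodoethyl)-3,3-dimethylcyclobutane-1-carboxylic acid | ICC[C@@H]1[C@H](C(=O)O)CC1(C)C | intermediate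
11 | (1R,2R)-2-(2-iodoethyl)-3,3-dimethylcyclobutane-1-carbonyl chloride | ICC[C@@H]1[C@H](C(=O)Cl)CC1(C)C | intermediate
12 | (1R,2R)-2-(2-iodoethyl)-N-methoxy-N,3,3-trimethylcyclobutane-1-carboxamide | ICC[C@@H]1[C@H](C(=O)N(C)OC)CC1(C)C | intermediate
13 | trans-communic acid, (1S,4aR,5S,8aR)-1,4a-dimethyl-6-methylidene-5-[(2E)-3-methylpenta-2,4-dien-1-yl]decahydronaphthalene-1-carboxylic acid | C=C/C(C)=C/C[C@H]1C(=C)CC[C@@H]2[C@]1(C)CCC[C@]2(C)C(=O)O | starting material
14 | 2-(trimethylsilyl)ethyl trans-communate | C=C/C(C)=C/C[C@H]1C(=C)CC[C@@H]2[C@]1(C)CCC[C@]2(C)C(=O)OCC[Si](C)(C)C | intermediate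
15 | Diels–Alder lactone acetal (cis-fused γ-lactone C14(=O)–O–C6; 6S menthyloxy, exo; H-4 cis to H-5 and H-12′; C19′ silylethyl ester) | O=C1O[C@H](O[C@H]5C[C@@H](C)CC[C@@H]5C(C)C)[C@H]2CC=C(C)[C@@H](C[C@H]3C(=C)CC[C@@H]4[C@]3(C)CCC[C@]4(C)C(=O)OCC[Si](C)(C)C)[C@@H]12 | intermediate
16 | lithium enolate of 15 (C14(OLi)=C4) | [Li]OC=1O[C@H](O[C@H]5C[C@@H](C)CC[C@@H]5C(C)C)[C@H]2CC=C(C)[C@@H](C[C@H]3C(=C)CC[C@@H]4[C@]3(C)CCC[C@]4(C)C(=O)OCC[Si](C)(C)C)C=12 | intermediate
17 | C4-alkylated lactone acetal (C4 quaternary, bearing C3H2–C2H2–C1 of the cis-(1R,9R)-cyclobutane N-methoxy-N-methyl amide) | O=C1O[C@H](O[C@H]5C[C@@H](C)CC[C@@H]5C(C)C)[C@H]2CC=C(C)[C@@H](C[C@H]3C(=C)CC[C@@H]4[C@]3(C)CCC[C@]4(C)C(=O)OCC[Si](C)(C)C)[C@@]12CC[C@@H]6[C@H](C(=O)N(C)OC)CC6(C)C | intermediate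
18 | lactol (pseudo-acid) of 17, C6–OH, both epimers | O=C1OC(O)[C@H]2CC=C(C)[C@@H](C[C@H]3C(=C)CC[C@@H]4[C@]3(C)CCC[C@]4(C)C(=O)OCC[Si](C)(C)C)[C@@]12CC[C@@H]6[C@H](C(=O)N(C)OC)CC6(C)C | intermediate
19 | vinyl acid (C5 vinyl, C14 acid) | C=C[C@H]2CC=C(C)[C@@H](C[C@H]3C(=C)CC[C@@H]4[C@]3(C)CCC[C@]4(C)C(=O)OCC[Si](C)(C)C)[C@]2(C(=O)O)CC[C@@H]6[C@H](C(=O)N(C)OC)CC6(C)C | intermediate
20 | bis[2-(trimethylsilyl)ethyl] ester of 19 | C=C[C@H]2CC=C(C)[C@@H](C[C@H]3C(=C)CC[C@@H]4[C@]3(C)CCC[C@]4(C)C(=O)OCC[Si](C)(C)C)[C@]2(C(=O)OCC[Si](C)(C)C)CC[C@@H]6[C@H](C(=O)N(C)OC)CC6(C)C | intermediate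
21 | cis methyl ketone (cyclobutane 1R,9R) | C=C[C@H]2CC=C(C)[C@@H](C[C@H]3C(=C)CC[C@@H]4[C@]3(C)CCC[C@]4(C)C(=O)OCC[Si](C)(C)C)[C@]2(C(=O)OCC[Si](C)(C)C)CC[C@@H]6[C@H](C(C)=O)CC6(C)C | intermediate
22 | trans methyl ketone (cyclobutane 1R,9S) | C=C[C@H]2CC=C(C)[C@@H](C[C@H]3C(=C)CC[C@@H]4[C@]3(C)CCC[C@]4(C)C(=O)OCC[Si](C)(C)C)[C@]2(C(=O)OCC[Si](C)(C)C)CC[C@@H]6[C@@H](C(C)=O)CC6(C)C | intermediate
23 | potassium enolate of 22 (C8(OK)=C15H2) | C=C[C@H]2CC=C(C)[C@@H](C[C@H]3C(=C)CC[C@@H]4[C@]3(C)CCC[C@]4(C)C(=O)OCC[Si](C)(C)C)[C@]2(C(=O)OCC[Si](C)(C)C)CC[C@@H]6[C@@H](C(=C)O[K])CC6(C)C | intermediate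
24 | alkenyl triflate (C9–C(OTf)=CH2) | C=C[C@H]2CC=C(C)[C@@H](C[C@H]3C(=C)CC[C@@H]4[C@]3(C)CCC[C@]4(C)C(=O)OCC[Si](C)(C)C)[C@]2(C(=O)OCC[Si](C)(C)C)CC[C@@H]6[C@@H](C(=C)OS(=O)(=O)C(F)(F)F)CC6(C)C | intermediate
25 | pinacol boronate (boron on C7) | CC1(C)OB(CC[C@H]2CC=C(C)[C@@H](C[C@H]3C(=C)CC[C@@H]4[C@]3(C)CCC[C@]4(C)C(=O)OCC[Si](C)(C)C)[C@]2(C(=O)OCC[Si](C)(C)C)CC[C@@H]6[C@@H](C(=C)OS(=O)(=O)C(F)(F)F)CC6(C)C)OC1(C)C | intermediate
26 | bis[2-(trimethylsilyl)ethyl] ester of the target | C=C1CC[C@H]2CC=C(C)[C@@H](C[C@H]3C(=C)CC[C@@H]4[C@]3(C)CCC[C@]4(C)C(=O)OCC[Si](C)(C)C)[C@]2(C(=O)OCC[Si](C)(C)C)CC[C@@H]2[C@@H]1CC2(C)C | intermediate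
27 | CNP0330729.1 | C=C1CC[C@H]2CC=C(C)[C@@H](C[C@H]3C(=C)CC[C@@H]4[C@]3(C)CCC[C@]4(C)C(=O)O)[C@]2(C(=O)O)CC[C@@H]2[C@@H]1CC2(C)C | target

**Totals**

Total step count: 17. Longest linear sequence: 15 steps (steps 1–6, then 9–17).

**Steps most likely to fail**

1. Step 16. The ring closure may lose to intermolecular coupling (oligomers), to protodeboronation or β-hydride elimination of the alkylpalladium species, or to hydrolysis of the triflate. Fallback: set out from 20. Vinylmagnesium bromide converts the N-methoxy-N-methyl amide into the vinyl ketone F1. Ring-closing metathesis (second-generation Grubbs catalyst, toluene, 80 °C, high dilution) between the C5 vinyl group and the enone gives the (Z)-cyclononenone F2. Conjugate reduction with [(Ph3P)CuH]6 gives the cis-fused ketone F3, and K2CO3 in MeOH equilibrates C9 to the trans-fused ketone F4. Wittig methylenation with Ph3P=CH2 then rejoins the route at 26.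

2. Step 8. The cycloaddition may proceed with the wrong orientation (the 2-methyl group of the diene opposes the directing effect of the 1-alkyl group), with incomplete facial or endo selectivity, or too slowly, so that the diene isomerizes or dimerizes. Fallback: set out from 14. Maleic anhydride (toluene, 80 °C), a symmetrical and far more reactive dienophile with no orientation problem, gives the endo anhydride F5. LiAlH(OtBu)3 (THF, −40 °C) reduces the less hindered carbonyl (C6) to the hydroxy lactone F6. Acetalization with (1S,2R,5S)-menthol (camphorsulfonic acid, toluene) gives 15 after chromatographic separation from the diastereomer that stems from the other diene face.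

3. Step 9. Elimination of HI from the primary iodide by the hindered enolate, O-alkylation, or decomposition of the enolate may outrun C-alkylation at the fully substituted carbon. Fallback: set out from 8. MeNH(OMe)·HCl/AlMe3 opens the lactone to the hydroxy amide F7, and Dess–Martin periodinane gives the aldehyde F8. Aldol addition of enolate 16 to F8 gives the β-hydroxy lactone F9 (the aldehyde is a far better electrophile and cannot eliminate). PhOC(S)Cl/pyridine gives the thionocarbonate F10, and Barton–McCombie deoxygenation (Bu3SnH, AIBN, toluene, 80 °C) rejoins the route at 17.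

Further compounds
F1 | step 16 | vinyl ketone (C9–C(=O)CH=CH2, cyclobutane cis) | C=C[C@H]2CC=C(C)[C@@H](C[C@H]3C(=C)CC[C@@H]4[C@]3(C)CCC[C@]4(C)C(=O)OCC[Si](C)(C)C)[C@]2(C(=O)OCC[Si](C)(C)C)CC[C@@H]6[C@H](C(=O)C=C)CC6(C)C
F2 | step 16 | (Z)-cyclononenone (C8=O, C6=C7), cis-fused to the cyclobutane | O=C1/C=C\[C@H]2CC=C(C)[C@@H](C[C@H]3C(=C)CC[C@@H]4[C@]3(C)CCC[C@]4(C)C(=O)OCC[Si](C)(C)C)[C@]2(C(=O)OCC[Si](C)(C)C)CC[C@@H]2[C@H]1CC2(C)C
F3 | step 16 | cis-fused C8 ketone | O=C1CC[C@H]2CC=C(C)[C@@H](C[C@H]3C(=C)CC[C@@H]4[C@]3(C)CCC[C@]4(C)C(=O)OCC[Si](C)(C)C)[C@]2(C(=O)OCC[Si](C)(C)C)CC[C@@H]2[C@H]1CC2(C)C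
F4 | step 16 | trans-fused C8 ketone | O=C1CC[C@H]2CC=C(C)[C@@H](C[C@H]3C(=C)CC[C@@H]4[C@]3(C)CCC[C@]4(C)C(=O)OCC[Si](C)(C)C)[C@]2(C(=O)OCC[Si](C)(C)C)CC[C@@H]2[C@@H]1CC2(C)C
F5 | step 8 | endo maleic anhydride adduct of 14 | O=C1OC(=O)[C@H]2CC=C(C)[C@@H](C[C@H]3C(=C)CC[C@@H]4[C@]3(C)CCC[C@]4(C)C(=O)OCC[Si](C)(C)C)[C@@H]12
F6 | step 8 | hydroxy lactone (C6–OH pseudo-acid) | O=C1OC(O)[C@H]2CC=C(C)[C@@H](C[C@H]3C(=C)CC[C@@H]4[C@]3(C)CCC[C@]4(C)C(=O)OCC[Si](C)(C)C)[C@@H]12
F7 | step 9 | (1R,2R)-2-(2-hydroxyethyl)-N-methoxy-N,3,3-trimethylcyclobutane-1-carboxamide | OCC[C@@H]1[C@H](C(=O)N(C)OC)CC1(C)C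
F8 | step 9 | (1R,2R)-N-methoxy-N,3,3-trimethyl-2-(2-oxoethyl)cyclobutane-1-carboxamide | O=CC[C@@H]1[C@H](C(=O)N(C)OC)CC1(C)C
F9 | step 9 | β-hydroxy lactone (C3–OH, both epimers) | O=C1O[C@H](O[C@H]5C[C@@H](C)CC[C@@H]5C(C)C)[C@H]2CC=C(C)[C@@H](C[C@H]3C(=C)CC[C@@H]4[C@]3(C)CCC[C@]4(C)C(=O)OCC[Si](C)(C)C)[C@@]12C(O)C[C@@H]6[C@H](C(=O)N(C)OC)CC6(C)C
F10 | step 9 | O-phenyl thionocarbonate of F9 | O=C1O[C@H](O[C@H]5C[C@@H](C)CC[C@@H]5C(C)C)[C@H]2CC=C(C)[C@@H](C[C@H]3C(=C)CC[C@@H]4[C@]3(C)CCC[C@]4(C)C(=O)OCC[Si](C)(C)C)[C@@]12C(OC(=S)Oc7ccccc7)C[C@@H]6[C@H](C(=O)N(C)OC)CC6(C)C
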